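**Retrosynthetic overview**

1. The target is two bibenzyls tied by a diaryl ether. All four benzene rings are bought (A = 4-hydroxyphenyl, B = 1,3,5-trisubstituted methoxy ring, C = para-phenylene, D = salicylic acid ring), so no ring is formed on the route; only the three linkers are made.
2. Last disconnection: one hydrogenation turns a stilbene C=C into the C–D ethylene bridge and removes two O-benzyl groups.
3. Key disconnection: the bond from ring-D C6 to the bridge carbon, made by Rh(III)-catalysed, carboxylate-directed dehydrogenative C–H/C–H coupling of 2-(benzyloxy)-4-methoxybenzoic acid with the terminal vinyl group of an A–B–C styrene. The enabling feature is the target's own CO2H on C1 of ring D: of its two ortho positions C2 carries oxygen, so a carboxylate-bound metal can reach only C6–H, the carbon that bears the bridge and the one that electrophilic chemistry (C3, C5) would avoid.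
4. Styrene fragment: Chan–Lam O-arylation of the ring-B phenol with 4-vinylphenylboronic acid; the phenol comes from hydroboration/B-alkyl Suzuki coupling of 4-benzyloxystyrene with 3-bromo-5-methoxyphenol.
5. Acid fragment: O-benzylation and saponification of methyl 4-methoxysalicylate.

Key step: step 5

Remark: the target has no stereocentre and no stereogenic double bond, so it is achiral and no step has to control configuration; the only stereo-element on the route is the E double bond of the key-step product, which the last step removes.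

**Route**

Step 1
Reactants: 1 1-(benzyloxy)-4-ethenylbenzene; 2 3-bromo-5-methoxyphenol
Product: 4 3-{2-[4-(benzyloxy)phenyl]ethyl}-5-methoxyphenol, via B-alkyl-9-BBN 3 (not isolated)
Conditions: 9-BBN, THF, 0 °C to rt; then 2, PdCl2(dppf) (cat.), aq. K3PO4, THF/DMF, 60 °C
Reagents that add atoms: none
Why: 9-BBN should add to the terminal alkene with anti-Markovnikov selectivity, and the primary alkylborane should then undergo a B-alkyl Suzuki–Miyaura coupling with the aryl bromide, the phenol being carried as its phenoxide.

Step 2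
Reactants: 4 3-{2-[4-(benzyloxy)phenyl]ethyl}-5-methoxyphenol; 5 (4-ethenylphenyl)boronic acid
Product: 6 1-{2-[4-(benzyloxy)phenyl]ethyl}-3-(4-ethenylphenoxy)-5-methoxybenzene
Conditions: Cu(OAc)2 (2 equiv), pyridine, 4 Å MS, CH2Cl2, dry air, rt
Reagents that add atoms: none
Why: Chan–Lam oxidative O-arylation of an electron-rich phenol with an arylboronic acid runs at room temperature and should leave the vinyl group and the benzyl ether untouched.

Step 3
Reactants: 7 methyl 2-hydroxy-4-methoxybenzoate
Product: 8 methyl 2-(benzyloxy)-4-methoxybenzoate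
Conditions: BnBr, K2CO3, DMF, 60 °C
Reagents that add atoms: benzyl bromide, BrCc1ccccc1
Why: Williamson ether synthesis on the chelated salicylate phenol should proceed cleanly with carbonate in DMF at moderate heat.

Step 4
Reactants: 8 methyl 2-(benzyloxy)-4-methoxybenzoate
Product: 9 2-(benzyloxy)-4-methoxybenzoic acid
Conditions: NaOH, THF/MeOH/H2O, 60 °C; then 1 M HCl
Reagents that add atoms: sodium hydroxide (aqueous; its oxygen becomes the carboxyl OH), [Na+].[OH-]
Why: ester saponification of a methyl benzoate with one ortho substituent should be straightforward, and the benzyl and methyl ethers are inert to hydroxide.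

Step 5
Reactants: 6 1-{2-[4-(benzyloxy)phenyl]ethyl}-3-(4-ethenylphenoxy)-5-methoxybenzene; 9 2-(benzyloxy)-4-methoxybenzoic acid (1.5 equiv)
Product: 10 2-(benzyloxy)-6-[(E)-2-(4-{3-[2-(4-(benzyloxy)phenyl)ethyl]-5-methoxyphenoxy}phenyl)ethenyl]-4-methoxybenzoic acid
Conditions: [Cp*RhCl2]2 (2.5 mol %), Cu(OAc)2 (2.2 equiv), DMF, 100 °C, N2
Reagents that add atoms: none
Why: The carboxylate of 9 binds Cp*Rh(III) and delivers it by concerted metalation–deprotonation to C6–H, giving a five-membered rhodacycle; the vinyl group of 6 then inserts with the aryl carbon adding to the terminal CH2, syn β-hydride elimination releases the alkene, and Cu(II) returns Rh(I) to Rh(III). The closest known reaction type is the Rh(III)-catalysed, carboxyl-directed oxidative ortho-olefination of 2-alkoxybenzoic acids with styrenes (a directed Fujiwara–Moritani, or dehydrogenative Heck, coupling). No ring is closed and no stereocentre is formed; the E geometry follows from syn insertion and syn β-hydride elimination and is removed in step 6. The step needs site selectivity for C6 over the more electron-rich C3 and C5, which is secured because C6–H is the only C–H ortho to the carboxyl group (C2 carries the benzyloxy group); this also rules out double olefination. It also needs linear regiochemistry and reaction at one alkene only, which the terminal styrene gives because 6 has no coordinating group and no other alkene.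

Step 6
Reactants: 10 2-(benzyloxy)-6-[(E)-2-(4-{3-[2-(4-(benzyloxy)phenyl)ethyl]-5-methoxyphenoxy}phenyl)ethenyl]-4-methoxybenzoic acid
Product: 11 2-hydroxy-6-[2-(4-{3-[2-(4-hydroxyphenyl)ethyl]-5-methoxyphenoxy}phenyl)ethyl]-4-methoxybenzoic acid (target)
Conditions: H2 (1 atm), 10% Pd/C, EtOAc/MeOH, rt
Reagents that add atoms: none
Why: heterogeneous catalytic hydrogenation should saturate the stilbene double bond and hydrogenolyse both benzyl aryl ethers in one operation, while the diaryl ether, methyl ethers and carboxylic acid are inert.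

**Compound list**

1 | 1-(benzyloxy)-4-ethenylbenzene (4-benzyloxystyrene) | C=Cc1ccc(OCc2ccccc2)cc1 | starting material
2 | 3-bromo-5-methoxyphenol | COc1cc(O)cc(Br)c1 | starting material
3 | 9-{2-[4-(benzyloxy)phenyl]ethyl}-9-borabicyclo[3.3.1]nonane (B-alkyl-9-BBN) | C(Cc1ccc(OCc2ccccc2)cc1)B1C2CCCC1CCC2 | intermediate
4 | 3-{2-[4-(benzyloxy)phenyl]ethyl}-5-methoxyphenol | COc1cc(O)cc(CCc2ccc(OCc3ccccc3)cc2)c1 | intermediate
5 | (4-ethenylphenyl)boronic acid | OB(O)c1ccc(C=C)cc1 | starting material
6 | 1-{2-[4-(benzyloxy)phenyl]ethyl}-3-(4-ethenylphenoxy)-5-methoxybenzene | COc1cc(CCc2ccc(OCc3ccccc3)cc2)cc(Oc2ccc(C=C)cc2)c1 | intermediate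
7 | methyl 2-hydroxy-4-methoxybenzoate | COC(=O)c1ccc(OC)cc1O | starting material
8 | methyl 2-(benzyloxy)-4-methoxybenzoate | COC(=O)c1ccc(OC)cc1OCc1ccccc1 | intermediate
9 | 2-(benzyloxy)-4-methoxybenzoic acid | OC(=O)c1ccc(OC)cc1OCc1ccccc1 | intermediate
10 | 2-(benzyloxy)-6-[(E)-2-(4-{3-[2-(4-(benzyloxy)phenyl)ethyl]-5-methoxyphenoxy}phenyl)ethenyl]-4-methoxybenzoic acid | COc1cc(CCc2ccc(OCc3ccccc3)cc2)cc(Oc2ccc(/C=C/c3cc(OC)cc(OCc4ccccc4)c3C(=O)O)cc2)c1 | intermediate
11 | 2-hydroxy-6-[2-(4-{3-[2-(4-hydroxyphenyl)ethyl]-5-methoxyphenoxy}phenyl)ethyl]-4-methoxybenzoic acid | COc1cc(CCc2ccc(O)cc2)cc(Oc2ccc(CCc3cc(OC)cc(O)c3C(=O)O)cc2)c1 | target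

**Step count and risks**

Total steps: 6. Longest linear sequence: 4 steps (1, 2, 5, 6; the acid branch 3, 4, 5, 6 is equally long).

Steps most likely to fail:

Step 5. The electron-rich, 2,6-disubstituted benzoic acid may lose CO2 under the hot oxidising conditions, the styrene may oligomerise before C–H insertion turns over, or the product acid may lactonise onto the new alkene. The fallback makes the same bond by cross-coupling of a pre-functionalised arene; it sets out from 6 and comes back to the route at 11. Purchased 5,7-dihydroxy-2,2-dimethyl-4H-1,3-benzodioxin-4-one would be methylated at the non-chelated 7-OH under Mitsunobu conditions (MeOH, PPh3, DIAD, THF) to 5-hydroxy-7-methoxy-2,2-dimethyl-4H-1,3-benzodioxin-4-one F1. Triflation (Tf2O, pyridine, CH2Cl2, 0 °C) would give 7-methoxy-2,2-dimethyl-4-oxo-4H-1,3-benzodioxin-5-yl trifluoromethanesulfonate F2. Styrene 6 would be hydroborated with 9-BBN (THF, rt) to the B-alkyl-9-BBN F3 and coupled in the same flask with F2 (PdCl2(dppf), aq. K3PO4, THF/DMF, 60 °C; B-alkyl Suzuki–Miyaura) to the benzodioxinone F4. Opening of the acetonide (KOH, DMSO/H2O, 80 °C, then acid) would give the salicylic acid F5, and hydrogenolysis of the remaining benzyl ether (H2, Pd/C) would give 11.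

Step 2. C–O bond formation at copper may be slow, so that protodeboronation, oxidative homocoupling of the boronic acid, or radical oligomerisation of its vinyl group consumes the partner first. The fallback sets out from 4 and comes back at 6. Nucleophilic aromatic substitution of 4 on 4-fluorobenzaldehyde (K2CO3, DMF, 120 °C) would give 4-(3-{2-[4-(benzyloxy)phenyl]ethyl}-5-methoxyphenoxy)benzaldehyde F6, and Wittig methylenation (Ph3PCH3Br, KOtBu, THF, 0 °C to rt) would give 6.

Step 1. Oxidative addition into the electron-rich bromophenoxide may be slow under the basic aqueous conditions, so that protodeboronation or β-hydride elimination of the alkylborane wins. The fallback sets out from 1 and 2 and comes back at 4. A Mizoroki–Heck reaction of 2 with 1 (Pd(OAc)2, P(o-tol)3, Et3N, DMF, 100 °C), which needs no organoboron partner and leaves the phenol largely un-ionised, would give 3-{(E)-2-[4-(benzyloxy)phenyl]ethenyl}-5-methoxyphenol F7. Diimide reduction (TsNHNH2, NaOAc, THF/H2O, reflux) would saturate the alkene without touching the benzyl ether and give 4.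

**Further compounds**

F1 | step 5 | 5-hydroxy-7-methoxy-2,2-dimethyl-4H-1,3-benzodioxin-4-one | CC1(C)OC(=O)c2c(O)cc(OC)cc2O1
F2 | step 5 | 7-methoxy-2,2-dimethyl-4-oxo-4H-1,3-benzodioxin-5-yl trifluoromethanesulfonate | CC1(C)OC(=O)c2c(OS(=O)(=O)C(F)(F)F)cc(OC)cc2O1
F3 | step 5 | 9-[2-(4-{3-[2-(4-(benzyloxy)phenyl)ethyl]-5-methoxyphenoxy}phenyl)ethyl]-9-borabicyclo[3.3.1]nonane | COc1cc(CCc2ccc(OCc3ccccc3)cc2)cc(Oc2ccc(CCB3C4CCCC3CCC4)cc2)c1
F4 | step 5 | 5-[2-(4-{3-[2-(4-(benzyloxy)phenyl)ethyl]-5-methoxyphenoxy}phenyl)ethyl]-7-methoxy-2,2-dimethyl-4H-1,3-benzodioxin-4-one | COc1cc(CCc2ccc(OCc3ccccc3)cc2)cc(Oc2ccc(CCc3cc(OC)cc4OC(C)(C)OC(=O)c34)cc2)c1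
F5 | step 5 | 2-[2-(4-{3-[2-(4-(benzyloxy)phenyl)ethyl]-5-methoxyphenoxy}phenyl)ethyl]-6-hydroxy-4-methoxybenzoic acid | COc1cc(CCc2ccc(OCc3ccccc3)cc2)cc(Oc2ccc(CCc3cc(OC)cc(O)c3C(=O)O)cc2)c1
F6 | step 2 | 4-(3-{2-[4-(benzyloxy)phenyl]ethyl}-5-methoxyphenoxy)benzaldehyde | COc1cc(CCc2ccc(OCc3ccccc3)cc2)cc(Oc2ccc(C=O)cc2)c1
F7 | step 1 | 3-{(E)-2-[4-(benzyloxy)phenyl]ethenyl}-5-methoxyphenol | COc1cc(O)cc(/C=C/c2ccc(OCc3ccccc3)cc2)c1
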